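The numbers in the tables were computed for substances that don't exist; the scatter is artificial.

I followed the coupling partner. The question is what this flask holds at 25 h and which late change adds target.

all flasks: substrate 0.10 M; initiator 2.5 mol%
- south-east: coupling partner 1 equiv; temperature 80 °C; the very flask that is asked about, followed so far
- east: coupling partner 2 equiv; temperature 75 °C; run made earlier
- flask: coupling partner 1.00 equiv; temperature 80 °C; time 25 h

- south-east (time / h: target / %, substrate / %): 1.50: 8.8, 88.6; 5.00: 17.4, 73.0; 8.00: 22.1, 68.1; 15.0: 24.3, 64.9; 20.0: 23.7, 63.2; 25.0: 24.8, 63.6
- east (time / min: target / %, substrate / %): 10.0: 1.0, 98.6; 15.0: 0.8, 96.5; 25.0: 2.1, 96.0; 40.0: 4.5, 92.3; 80.0: 9.4, 85.2; 120: 13.1, 79.8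

(each reading ± 0.5 percentage points)

- target, in percent of the substrate first charged, at 25 h
- which option adds most target ("none" when 2 percentage points or less is all one gets) (Saturday's / Friday's / Wednesday's / Thursday's / none)
- target present, in percent of the substrate first charged, after Friday's
- target present, in percent of the substrate first charged, after Thursday's

- Saturday's: at 25 h raise the temperature by 25 K, then wait 25 h
- Friday's: at 25 h take out 90% of the by-product then present, then wait 25 h
- Wednesday's: change nothing and wait 25 h more
- Thursday's: at 25 h add coupling partner, 50.0% of the amount charged, then wait 25 h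

- additions leave the volume as it is
- a reading or a percentage of target counts all its forms, free or not
- a reading of substrate is of its free form alone

How far had the flask gone? In the south-east run, which is this flask followed so far, the target readings from 15.0 h on averaged 24.3%. They differed by about the scatter, so I took that for "now". The rise to it had a time constant τ of about 3.96 h, read at 5.00 h, and 25 h is 6.31 of those. So I expected nothing from waiting.

What had stopped it? Substrate was not lacking, since the reading at 25.0 h shows more of it free, 63.6%, than target made. The readings do not show the partner, and my bet was that it was the limiting reagent. Each partner molecule then meets a fork: it becomes target or it is lost. With one partner charged per substrate, the plateau is φ, the chance that one partner molecule ends as target, about a quarter.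

What then pays? On this reckoning, an option that brings no partner leaves target near 24.3%, Friday's included. Thursday's brings partner, worth 12 percentage points, so I committed to Thursday's at 36.4%.

The forecast gave 24.5% now, 35% after Friday's and 29% after Thursday's, and chose Friday's, reasoning: “Removing by-product releases bound substrate and pulls the equilibrium forward”.

The flask gave 24.3% at 25 h, 24.4% after Friday's and 33.2% after Thursday's, so the best option was Thursday's.

    first chain carrier → ended carrier (k = 18000 h⁻¹, Ea = 76.0 kJ mol⁻¹)
    coupling partner + first chain carrier → target + second chain carrier (k = 2.30 × 10⁷ M⁻¹ h⁻¹, Ea = 43.0 kJ mol⁻¹)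
    substrate + target ⇌ idle adduct, settled at all times (K = 12.0 M⁻¹, ΔH = 9.00 kJ mol⁻¹)
    coupling partner → decomposed reagent (k = 0.190 h⁻¹, Ea = 110 kJ mol⁻¹)
    initiator → 2 initiating radical (k = 0.0240 h⁻¹, Ea = 129 kJ mol⁻¹)
    2 first chain carrier → ended chains (k = 1.20 × 10⁹ M⁻¹ s⁻¹, Ea = 10.0 kJ mol⁻¹)
    substrate + initiating radical → capped initiator + first chain carrier (k = 2.10 × 10⁵ M⁻¹ s⁻¹, Ea = 23.0 kJ mol⁻¹)
    substrate + second chain carrier → by-product + first chain carrier (k = 47000 M⁻¹ s⁻¹, Ea = 23.0 kJ mol⁻¹)
    (constants at 80 °C)

At 25.0 h the flask held 0.225% of its charged partner. Thursday's gain in target came to 17.8% of the partner added, less than φ. A neighbour charged with 2.50 equiv from the start has φ predicting 60.8%, and it gave 60.8%.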